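**Strategy.** The target is a linear trimer of one flavan unit, so the route rests on two C4→C6 Friedel–Crafts disconnections and on a single monomer, tri-O-benzylepioritin. The pyran ring C of this monomer, and hence that of the top unit, is not closed directly: it is grown from a cis-2-aryl-2,3-dihydrobenzofuran-3-ylmethyl mesylate. The key step exploits that C4a of ring A is para to the C7 oxygen and ortho to O1; this carbon migrates from C3 to the exocyclic CH2 (the future C4) through a phenonium ion, and water opens the ion at C3. One operation thus delivers the ring O1–C2–C3–C4–C4a–C8a and the 3-hydroxyl cis to the 2-aryl group.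

Key step: step 8

Assumption: the sense of induction of Rh2(R-PTTL)4 in step 6 is taken by analogy with simpler 2-benzyloxyphenyl diazoacetates; if it proves opposite, Rh2(S-PTTL)4 is used instead.
Numbering: flavan numbering (O1, C2, C3, C4, C4a, C5–C8, C8a) is used in the Why lines also for the precursor atoms that become these positions; epioritin is (2R,3R)-2,3-cis-7,8,4'-trihydroxyflavan-3-ol and α/β refer to the usual flavan drawing.

Step 1
Reactants: 1 2,3,4-trihydroxybenzaldehyde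
Product: 2 3,4-bis(benzyloxy)-2-hydroxybenzaldehyde
Conditions: BnBr (2.1 equiv), K2CO3, DMF, rt
Reagents that add atoms: benzyl bromide, BrCc1ccccc1
Why: Williamson etherification; the 4- and 3-phenoxides should react while the 2-hydroxyl, hydrogen-bonded to the formyl group, stays free.

Step 2
Reactants: 2 3,4-bis(benzyloxy)-2-hydroxybenzaldehyde; 3 4-(benzyloxy)benzyl chloride
Product: 4 3,4-bis(benzyloxy)-2-{[4-(benzyloxy)benzyl]oxy}benzaldehyde
Conditions: K2CO3, KI (cat.), DMF, 70 °C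
Reagents that add atoms: none
Why: Williamson etherification of the chelated phenol at higher temperature; the new OCH2 carbon is the future C2 and already carries ring B.

Step 3
Reactants: 4 3,4-bis(benzyloxy)-2-{[4-(benzyloxy)benzyl]oxy}benzaldehyde
Product: 5 (E)-N-tosylhydrazone of aldehyde 4
Conditions: TsNHNH2, MeOH, rt
Reagents that add atoms: 4-methylbenzenesulfonohydrazide, Cc1ccc(cc1)S(=O)(=O)NN
Why: hydrazone condensation under neutral conditions, which spares the acid-labile 4-benzyloxybenzyl aryl ether.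

Step 4
Reactants: 5 (E)-N-tosylhydrazone of aldehyde 4
Product: 6 methyl 2-(3,4-bis(benzyloxy)-2-{[4-(benzyloxy)benzyl]oxy}phenyl)acetate
Conditions: LiOtBu, Pd2(dba)3 (2.5 mol %), CO (1 atm), MeOH, ClCH2CH2Cl, 60 °C
Reagents that add atoms: carbon monoxide, [C-]#[O+]; methanol, CO
Why: Bamford–Stevens formation of the aryldiazomethane, palladium carbene formation, CO insertion to the aryl ketene and methanolysis (palladium-catalysed carbene carbonylation) should homologate the aldehyde by one carbon without acid.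

Step 5
Reactants: 6 methyl 2-(3,4-bis(benzyloxy)-2-{[4-(benzyloxy)benzyl]oxy}phenyl)acetate
Product: 7 methyl 2-diazo-2-(3,4-bis(benzyloxy)-2-{[4-(benzyloxy)benzyl]oxy}phenyl)acetate
Conditions: p-ABSA, DBU, MeCN, 0 °C to rt
Reagents that add atoms: 4-acetamidobenzenesulfonyl azide, CC(=O)Nc1ccc(cc1)S(=O)(=O)N=[N+]=[N-]
Why: Regitz diazo transfer to the enolate of the aryl acetate.

Step 6
Reactants: 7 methyl 2-diazo-2-(3,4-bis(benzyloxy)-2-{[4-(benzyloxy)benzyl]oxy}phenyl)acetate
Product: 8 methyl (2S,3R)-6,7-bis(benzyloxy)-2-[4-(benzyloxy)phenyl]-2,3-dihydro-1-benzofuran-3-carboxylate (2,3-cis)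
Conditions: Rh2(R-PTTL)4 (dirhodium tetrakis[N-phthaloyl-(R)-tert-leucinate], 1 mol %), toluene, −60 °C
Reagents that add atoms: none
Why: intramolecular 1,5 C–H insertion of the donor/acceptor rhodium carbenoid into the ether CH2 activated by oxygen and the 4-benzyloxyphenyl group; the compact insertion transition state should give the cis isomer, and the chiral carboxylate ligands set the absolute configuration at C2 and C3.

Step 7
Reactants: 8 methyl (2S,3R)-6,7-bis(benzyloxy)-2-[4-(benzyloxy)phenyl]-2,3-dihydro-1-benzofuran-3-carboxylate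
Product: 9 [(2S,3S)-6,7-bis(benzyloxy)-2-[4-(benzyloxy)phenyl]-2,3-dihydro-1-benzofuran-3-yl]methanol (2,3-cis)
Conditions: i-Bu2AlH, CH2Cl2, −78 °C; aq. potassium sodium tartrate
Reagents that add atoms: none
Why: non-basic hydride reduction of the ester (i-Bu2AlH reduction), chosen so that the epimerisable cis centre next to the ester is not equilibrated to trans.

Step 8
Reactants: 9 [(2S,3S)-6,7-bis(benzyloxy)-2-[4-(benzyloxy)phenyl]-2,3-dihydro-1-benzofuran-3-yl]methanol
Product: 12 (2R,3R)-7,8-bis(benzyloxy)-2-[4-(benzyloxy)phenyl]chroman-3-ol, via primary mesylate 10 (not isolated), via phenonium methanesulfonate 11 (not isolated)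
Conditions: Ms2O, 2,6-lutidine, CH2Cl2, 0 °C; then HFIP–H2O (9:1), 2,6-lutidine, 40 °C
Reagents that add atoms: methanesulfonic anhydride, CS(=O)(=O)OS(C)(=O)=O (atoms in intermediates 10 and 11 only); water, O
Why: Mesylation turns the exocyclic CH2 (future C4) into a leaving-group site; in the ionising, poorly nucleophilic medium the electron-rich ring A (C4a para to the 7-benzyloxy group, ortho to O1) displaces mesylate from the rear to give the bridged phenonium ion 11, and water opens its cyclopropane at C3 anti to C4a, so that the C3–C4a bond is exchanged for a C4–C4a bond and the five-membered ring becomes the pyran ring. The closest known reaction type is the aryl-assisted solvolysis of 2-arylethyl sulfonates with 1,2-aryl shift (Wagner–Meerwein, neophyl-type ring enlargement, as in 9-fluorenylmethanol to phenanthrene). The six-membered ring is closed by a 3-exo-tet attack of C4a on C4 followed by opening of the spiro-cyclopropane, a net 1,2-shift that enlarges the ring by one atom. The new C3 stereocentre is set by inversion, because water enters anti to the departing C4a; this translates the cis relationship of aryl and CH2OMs in 9 into the 2,3-cis relationship of aryl and hydroxyl in 12, while C2 is untouched. The step needs opening at C3 and not at the CH2 carbon, and substitution and not elimination: opening at C3 relieves the strain of the bicyclic ion, whereas opening at CH2 only returns 9, and neither the C2–H bond nor the ring B bond is antiperiplanar to the breaking C3–C4a bond, which should disfavour hydride and ring B shifts; 2,6-lutidine buffers the acid.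

Step 9
Reactants: 12 (2R,3R)-7,8-bis(benzyloxy)-2-[4-(benzyloxy)phenyl]chroman-3-ol
Product: 13 (2R,3R,4S)-7,8-bis(benzyloxy)-2-[4-(benzyloxy)phenyl]-4-(2-ethoxyethoxy)chroman-3-ol (2,3-cis-3,4-trans, 4β-ether)
Conditions: DDQ (2 equiv), EtOCH2CH2OH, CH2Cl2, rt
Reagents that add atoms: 2-ethoxyethanol, CCOCCO
Why: DDQ benzylic oxidation; hydride is abstracted from C4 (para to the C7 oxygen, ortho to O1) and the alcohol adds to the cation anti to the axial 3-hydroxyl, which sets C4 as the 4β-ether.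

Step 10
Reactants: 12 (2R,3R)-7,8-bis(benzyloxy)-2-[4-(benzyloxy)phenyl]chroman-3-ol
Product: 14 tert-butyl (2R,3R)-7,8-bis(benzyloxy)-2-[4-(benzyloxy)phenyl]chroman-3-yl carbonate
Conditions: Boc2O, DMAP (cat.), CH2Cl2, rt
Reagents that add atoms: di-tert-butyl dicarbonate, CC(C)(C)OC(=O)OC(=O)OC(C)(C)C
Why: DMAP-catalysed O-acylation of the secondary alcohol, which installs the internal oxygen nucleophile for step 11.

Step 11
Reactants: 14 tert-butyl (2R,3R)-7,8-bis(benzyloxy)-2-[4-(benzyloxy)phenyl]chroman-3-yl carbonate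
Product: 15 (2R,3S,4R)-7,8-bis(benzyloxy)-2-[4-(benzyloxy)phenyl]chromane-3,4-diyl carbonate (tri-O-benzylteracacidin 3,4-carbonate, 2,3-cis-3,4-cis)
Conditions: DDQ (1.5 equiv), 4 Å MS, CH2Cl2, rt
Reagents that add atoms: none
Why: DDQ benzylic oxidation with neighbouring-group capture; the C4 cation is trapped 5-exo by the carbonyl oxygen of the 3α-O-Boc group with loss of isobutene, and the tether forces the new C4–O bond cis to the C3–O bond (4α).

Step 12
Reactants: 13 4β-(2-ethoxyethoxy)-tri-O-benzylepioritin; 15 tri-O-benzylteracacidin 3,4-carbonate (3 equiv, excess recovered)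
Product: 16 hexa-O-benzyl-epioritin-(4β→6)-epioritin-4α-ol 3,4-carbonate (upper unit 2,3-cis-3,4-trans, lower unit all-cis)
Conditions: TMSOTf (cat.), CH2Cl2, −78 to −40 °C; aq. NaHCO3
Reagents that add atoms: none
Why: Friedel–Crafts benzylation; Lewis-acid ionisation of the chelating 4-ether gives the C4 cation, which should attack C6 of 15 (para to O1, ortho to the 7-benzyloxy group) from the face anti to the 3-hydroxyl (4β), while the carbonate keeps the benzylic C4 oxygen of 15 from ionising and the excess of 15 suppresses self-condensation.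

Step 13
Reactants: 13 4β-(2-ethoxyethoxy)-tri-O-benzylepioritin; 16 hexa-O-benzyl dimer carbonate (2 equiv, excess recovered)
Product: 17 nona-O-benzyl-epioritin-(4β→6)-epioritin-(4β→6)-epioritin-4α-ol 3,4-carbonate (carbonate on the lower unit)
Conditions: TMSOTf (cat.), CH2Cl2, −78 to −40 °C; aq. NaHCO3
Reagents that add atoms: none
Why: second Friedel–Crafts benzylation; the only unhindered nucleophilic position of 16 is C6 of its upper unit (C6 of the lower unit is substituted, both C5 positions are peri-hindered), and attack anti to the 3-hydroxyl again sets the 4β configuration.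

Step 14
Reactants: 17 nona-O-benzyl trimer carbonate
Product: 18 nona-O-benzyl-epioritin-(4β→6)-epioritin-(4β→6)-epioritin-4α-ol
Conditions: K2CO3 (cat.), MeOH–THF, rt
Reagents that add atoms: none
Why: transesterification of the cyclic carbonate with methanol; it is done while all phenols are still benzylated so that no quinone methide can form at C4.

Step 15
Reactants: 18 nona-O-benzyl-epioritin-(4β→6)-epioritin-(4β→6)-epioritin-4α-ol
Product: 19 epioritin-(4β→6)-epioritin-(4β→6)-epioritin-4α-ol (CNP0140823.1)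
Conditions: H2 (1 atm), Pd(OH)2/C, THF–MeOH, rt, neutral, short contact time
Reagents that add atoms: none
Why: catalytic hydrogenolysis of the nine aryl benzyl ethers; under neutral conditions these should cleave faster than the cyclic C2–O1 ether and the free benzylic C4 hydroxyl.

**Compound list**

1 | 2,3,4-trihydroxybenzaldehyde | O=Cc1ccc(O)c(O)c1O | starting material
2 | 3,4-bis(benzyloxy)-2-hydroxybenzaldehyde | O=Cc1ccc(OCc2ccccc2)c(OCc2ccccc2)c1O | intermediate
3 | 4-(benzyloxy)benzyl chloride | ClCc1ccc(OCc2ccccc2)cc1 | starting material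
4 | 3,4-bis(benzyloxy)-2-{[4-(benzyloxy)benzyl]oxy}benzaldehyde | O=Cc1ccc(OCc2ccccc2)c(OCc2ccccc2)c1OCc1ccc(OCc2ccccc2)cc1 | intermediate
5 | (E)-N-tosylhydrazone of 4 | Cc1ccc(cc1)S(=O)(=O)N/N=C/c1ccc(OCc2ccccc2)c(OCc2ccccc2)c1OCc1ccc(OCc2ccccc2)cc1 | intermediate
6 | methyl 2-(3,4-bis(benzyloxy)-2-{[4-(benzyloxy)benzyl]oxy}phenyl)acetate | COC(=O)Cc1ccc(OCc2ccccc2)c(OCc2ccccc2)c1OCc1ccc(OCc2ccccc2)cc1 | intermediate
7 | methyl 2-diazo-2-(3,4-bis(benzyloxy)-2-{[4-(benzyloxy)benzyl]oxy}phenyl)acetate | COC(=O)C(=[N+]=[N-])c1ccc(OCc2ccccc2)c(OCc2ccccc2)c1OCc1ccc(OCc2ccccc2)cc1 | intermediate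
8 | methyl (2S,3R)-6,7-bis(benzyloxy)-2-[4-(benzyloxy)phenyl]-2,3-dihydro-1-benzofuran-3-carboxylate (cis) | COC(=O)[C@@H]1c2ccc(OCc3ccccc3)c(OCc3ccccc3)c2O[C@@H]1c1ccc(OCc2ccccc2)cc1 | intermediate
9 | [(2S,3S)-6,7-bis(benzyloxy)-2-[4-(benzyloxy)phenyl]-2,3-dihydro-1-benzofuran-3-yl]methanol (cis) | OC[C@@H]1c2ccc(OCc3ccccc3)c(OCc3ccccc3)c2O[C@@H]1c1ccc(OCc2ccccc2)cc1 | intermediate
10 | methanesulfonate of 9 (primary mesylate) | CS(=O)(=O)OC[C@@H]1c2ccc(OCc3ccccc3)c(OCc3ccccc3)c2O[C@@H]1c1ccc(OCc2ccccc2)cc1 | intermediate (not isolated)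
11 | bridged phenonium ion (C4 and C3 both bonded to C4a, charge drawn on the 7-oxygen), methanesulfonate ion pair | C1[C@H]2[C@@H](c3ccc(OCc4ccccc4)cc3)OC3=C(OCc4ccccc4)C(=[O+]Cc4ccccc4)C=C[C@]123.CS(=O)(=O)[O-] | intermediate (not isolated)
12 | (2R,3R)-7,8-bis(benzyloxy)-2-[4-(benzyloxy)phenyl]chroman-3-ol (tri-O-benzylepioritin, 2,3-cis) | c1cc2c(c(OCc3ccccc3)c1OCc1ccccc1)O[C@H](c1ccc(OCc3ccccc3)cc1)[C@H](O)C2 | intermediate
13 | (2R,3R,4S)-7,8-bis(benzyloxy)-2-[4-(benzyloxy)phenyl]-4-(2-ethoxyethoxy)chroman-3-ol (4β-ether) | c1cc2c(c(OCc3ccccc3)c1OCc1ccccc1)O[C@H](c1ccc(OCc3ccccc3)cc1)[C@H](O)[C@H]2OCCOCC | intermediate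
14 | tert-butyl (2R,3R)-7,8-bis(benzyloxy)-2-[4-(benzyloxy)phenyl]chroman-3-yl carbonate | c1cc2c(c(OCc3ccccc3)c1OCc1ccccc1)O[C@H](c1ccc(OCc3ccccc3)cc1)[C@H](OC(=O)OC(C)(C)C)C2 | intermediate
15 | (2R,3S,4R)-7,8-bis(benzyloxy)-2-[4-(benzyloxy)phenyl]chromane-3,4-diyl carbonate (all-cis) | c1cc2c(c(OCc3ccccc3)c1OCc1ccccc1)O[C@H](c1ccc(OCc3ccccc3)cc1)[C@H]1[C@@H]2OC(=O)O1 | intermediate
16 | hexa-O-benzyl-epioritin-(4β→6)-epioritin-4α-ol 3,4-carbonate | c1cc2c(c(OCc3ccccc3)c1OCc1ccccc1)O[C@H](c1ccc(OCc3ccccc3)cc1)[C@H](O)[C@H]2c1cc2c(c(OCc3ccccc3)c1OCc1ccccc1)O[C@H](c1ccc(OCc3ccccc3)cc1)[C@H]1[C@@H]2OC(=O)O1 | intermediate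
17 | nona-O-benzyl-epioritin-(4β→6)-epioritin-(4β→6)-epioritin-4α-ol 3,4-carbonate | c1cc2c(c(OCc3ccccc3)c1OCc1ccccc1)O[C@H](c1ccc(OCc3ccccc3)cc1)[C@H](O)[C@H]2c1cc2c(c(OCc3ccccc3)c1OCc1ccccc1)O[C@H](c1ccc(OCc3ccccc3)cc1)[C@H](O)[C@H]2c1cc2c(c(OCc3ccccc3)c1OCc1ccccc1)O[C@H](c1ccc(OCc3ccccc3)cc1)[C@H]1[C@@H]2OC(=O)O1 | intermediate
18 | nona-O-benzyl-epioritin-(4β→6)-epioritin-(4β→6)-epioritin-4α-ol | c1cc2c(c(OCc3ccccc3)c1OCc1ccccc1)O[C@H](c1ccc(OCc3ccccc3)cc1)[C@H](O)[C@H]2c1cc2c(c(OCc3ccccc3)c1OCc1ccccc1)O[C@H](c1ccc(OCc3ccccc3)cc1)[C@H](O)[C@H]2c1cc2c(c(OCc3ccccc3)c1OCc1ccccc1)O[C@H](c1ccc(OCc3ccccc3)cc1)[C@H](O)[C@@H]2O | intermediate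
19 | epioritin-(4β→6)-epioritin-(4β→6)-epioritin-4α-ol (CNP0140823.1) | Oc1ccc([C@H]2Oc3c(ccc(O)c3O)[C@H](c3cc4c(c(O)c3O)O[C@H](c3ccc(O)cc3)[C@H](O)[C@H]4c3cc4c(c(O)c3O)O[C@H](c3ccc(O)cc3)[C@H](O)[C@@H]4O)[C@H]2O)cc1 | target

**Count.** Total: 15 steps. Longest linear sequence: 14 steps (steps 1–8 and 10–15).

**Steps most likely to fail**

Step 8 (key step). The phenonium ion may lose a proton (elimination to a chromene) or take up water at its CH2 terminus, and partial ionisation at C2 in the ionising medium would erode the cis relationship. The fallback sets out from 9 and returns at 12; it keeps the aryl-shift ring expansion but makes elimination the intended course and sets C3 afterwards. Mesylate 10 is heated in HFIP with 2,6-di-tert-butylpyridine in the absence of water to give (2S)-7,8-bis(benzyloxy)-2-[4-(benzyloxy)phenyl]-2H-chromene F1 (C2 keeps its spatial arrangement). Hydroboration–oxidation (BH3·THF; H2O2, NaOH), with boron adding at C3 anti to the 2-aryl group, should give (2R,3S)-7,8-bis(benzyloxy)-2-[4-(benzyloxy)phenyl]chroman-3-ol F2 (2,3-trans). Dess–Martin oxidation gives (2R)-7,8-bis(benzyloxy)-2-[4-(benzyloxy)phenyl]chroman-3-one F3, and LiBH(s-Bu)3 at −78 °C delivers hydride anti to the 2-aryl group to give the 2,3-cis alcohol 12.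

Step 13 (the same issue applies to step 12). Electrophile and nucleophile carry the same weakly nucleophilic pyrogallol-type ring A, so self-condensation of the cation precursor, attack at C5 and over-alkylation of the product may compete. The fallback sets out from 12 and 16 and returns at 19; it caps the nucleophilic position of the electrophile with bromine so that an equimolar coupling becomes possible. NBS in CH2Cl2 at −20 °C should brominate 12 at C6 to give (2R,3R)-6-bromo-7,8-bis(benzyloxy)-2-[4-(benzyloxy)phenyl]chroman-3-ol F4. DDQ with 2-ethoxyethanol gives (2R,3R,4S)-6-bromo-7,8-bis(benzyloxy)-2-[4-(benzyloxy)phenyl]-4-(2-ethoxyethoxy)chroman-3-ol F5. Coupling of F5 with 16 (TMSOTf, CH2Cl2, −78 to −40 °C) gives the 6-bromo derivative (upper unit) of trimer carbonate 17, F6. K2CO3 in MeOH gives the 6-bromo derivative (upper unit) of nona-O-benzyl trimer 18, F7. Hydrogenolysis with H2, Pd(OH)2/C and Et3N removes the bromine and the benzyl ethers together and gives 19.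

Step 15. Hydrogenolysis of the benzylic C4–O bond of the lower unit may compete with cleavage of the nine benzyl ethers. The fallback sets out from 18 and returns at 19; it carries the lower C4 through the hydrogenolysis at the ketone oxidation level. MnO2 in CH2Cl2 should oxidise only the benzylic C4 hydroxyl to give the 4-oxo (lower unit) analogue of 18, F8. H2 with Pd(OH)2/C then gives the free phenolic 4-oxo trimer F9. NaBH4 with CeCl3 in MeOH at −40 °C should deliver hydride anti to the axial 3-hydroxyl and give the 3,4-cis diol 19.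

**Further compounds**

F1 | step 8 | (2S)-7,8-bis(benzyloxy)-2-[4-(benzyloxy)phenyl]-2H-chromene | c1cc2c(c(OCc3ccccc3)c1OCc1ccccc1)O[C@H](c1ccc(OCc3ccccc3)cc1)C=C2
F2 | step 8 | (2R,3S)-7,8-bis(benzyloxy)-2-[4-(benzyloxy)phenyl]chroman-3-ol (2,3-trans) | c1cc2c(c(OCc3ccccc3)c1OCc1ccccc1)O[C@H](c1ccc(OCc3ccccc3)cc1)[C@@H](O)C2
F3 | step 8 | (2R)-7,8-bis(benzyloxy)-2-[4-(benzyloxy)phenyl]chroman-3-one | c1cc2c(c(OCc3ccccc3)c1OCc1ccccc1)O[C@H](c1ccc(OCc3ccccc3)cc1)C(=O)C2
F4 | step 13 | (2R,3R)-6-bromo-7,8-bis(benzyloxy)-2-[4-(benzyloxy)phenyl]chroman-3-ol | Brc1cc2c(c(OCc3ccccc3)c1OCc1ccccc1)O[C@H](c1ccc(OCc3ccccc3)cc1)[C@H](O)C2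
F5 | step 13 | (2R,3R,4S)-6-bromo-7,8-bis(benzyloxy)-2-[4-(benzyloxy)phenyl]-4-(2-ethoxyethoxy)chroman-3-ol | Brc1cc2c(c(OCc3ccccc3)c1OCc1ccccc1)O[C@H](c1ccc(OCc3ccccc3)cc1)[C@H](O)[C@H]2OCCOCC
F6 | step 13 | 6-bromo derivative (upper unit) of trimer carbonate 17 | Brc1cc2c(c(OCc3ccccc3)c1OCc1ccccc1)O[C@H](c1ccc(OCc3ccccc3)cc1)[C@H](O)[C@H]2c1cc2c(c(OCc3ccccc3)c1OCc1ccccc1)O[C@H](c1ccc(OCc3ccccc3)cc1)[C@H](O)[C@H]2c1cc2c(c(OCc3ccccc3)c1OCc1ccccc1)O[C@H](c1ccc(OCc3ccccc3)cc1)[C@H]1[C@@H]2OC(=O)O1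
F7 | step 13 | 6-bromo derivative (upper unit) of nona-O-benzyl trimer 18 | Brc1cc2c(c(OCc3ccccc3)c1OCc1ccccc1)O[C@H](c1ccc(OCc3ccccc3)cc1)[C@H](O)[C@H]2c1cc2c(c(OCc3ccccc3)c1OCc1ccccc1)O[C@H](c1ccc(OCc3ccccc3)cc1)[C@H](O)[C@H]2c1cc2c(c(OCc3ccccc3)c1OCc1ccccc1)O[C@H](c1ccc(OCc3ccccc3)cc1)[C@H](O)[C@@H]2O
F8 | step 15 | 4-oxo (lower unit) analogue of nona-O-benzyl trimer 18 | c1cc2c(c(OCc3ccccc3)c1OCc1ccccc1)O[C@H](c1ccc(OCc3ccccc3)cc1)[C@H](O)[C@H]2c1cc2c(c(OCc3ccccc3)c1OCc1ccccc1)O[C@H](c1ccc(OCc3ccccc3)cc1)[C@H](O)[C@H]2c1cc2c(c(OCc3ccccc3)c1OCc1ccccc1)O[C@H](c1ccc(OCc3ccccc3)cc1)[C@H](O)C2=O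
F9 | step 15 | free phenolic 4-oxo (lower unit) trimer | Oc1ccc([C@H]2Oc3c(ccc(O)c3O)[C@H](c3cc4c(c(O)c3O)O[C@H](c3ccc(O)cc3)[C@H](O)[C@H]4c3cc4c(c(O)c3O)O[C@H](c3ccc(O)cc3)[C@H](O)C4=O)[C@H]2O)cc1
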